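Imd is the product wanted from the midnight flask, and at 8.0 d a choice falls due: wait, heat, add Rea, or take Imd out.

the same everywhere: temperature 40 °C

| run | Sub | Rea | remark | time |
|---|---|---|---|---|
| midnight | 0.10 M | 0.11 M | the very flask that is asked about, followed so far |  |
| winter | 0.20 M | 0.11 M | run made earlier |  |
| flask | 0.10 M | 0.110 M |  | 8.0 d |

- midnight (time / d: Imd / %): 0.833: 7.9; 1.67: 12.1; 3.00: 13.6; 4.00: 12.7; 5.00: 14.9; 6.00: 13.1
- winter (time / d: Imd / %): 0.167: 1.6; 0.500: 3.2; 0.833: 4.5; 1.25: 6.6; 2.08: 5.6; 2.50: 3.0; 3.00: 5.7

(each reading ± 1 percentage point)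

- teal: change nothing and wait 4.0 d more
- violet: at 8.0 d raise the temperature by 20 K, then wait 4.0 d
- green: at 8.0 d add Rea, 50.0% of the amount charged, then wait 4.0 d
- blue: at 8.0 d take out 90% of the Imd then present, then wait 4.0 d

1. Imd, in percent of the Sub first charged, at 8.0 d
2. what to do for the largest gain in Imd; "none" if nothing gains more than 2 percentage points (teal / violet / green / blue / none)
3. Imd present, with what was taken out counted in, in percent of the Sub first charged, after violet
4. Imd present, with what was taken out counted in, in percent of the Sub first charged, after green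

- Imd taken out counts as made
- candidate steps: Sub + Rea -> Sub.Rea; Rea + Sub.Rea -> Imd; Rea + Imd -> Rea.Imd; Imd <-> Sid
- additions bring no volume worth counting
- the earlier runs do not show what temperature does; that part of a forecast is a guess

The choice hangs on whether the midnight flask is still moving. The midnight readings show no trend from 3.00 d on, and the winter readings wander around a level from 1.25 d on. A level can be frozen, so each run is replaced by the mean of those readings, its plateau, with Rea counted in equivalents per Sub:

midnight: 13.6% of the Sub charged, at 1.10 equivalents

winter: 5.22% of the Sub charged, at 0.550 equivalents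

Rea is taken here as the limiting reagent, with the plateau read lower in the run with fewer equivalents. The difference between the plateaus, divided by the difference in equivalents, gives:

15.2% of the Sub charged per equivalent

This is the Rea return, the Imd plateau gained per extra equivalent of Rea. It assumes that the ratio of the charges counts, not their concentrations.

Teal adds no Rea, so this reckoning leaves the midnight flask on its plateau. Green adds 0.550 equivalents:

13.6% + 8.4 percentage points = 22.0%

Violet and blue add no Rea, so the return is silent on them, and the earlier runs do not show what temperature does. The reckoning commits to green.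

The forecast gives 13.5% at 8.0 d, 13.5% after violet and 22% after green, and says “Green is the best bet, though uncertain”.

The flask gives 14.7% at 8.0 d. Green gains most, reaching 22.8% with a gain of 8.1 points. Blue gains 4.1 points, violet 3.6 points (reaching 18.4%) and teal 0.021 points.

    Sub + Rea → Sub.Rea (k = 0.580 L mol⁻¹ h⁻¹, Ea = 65.0 kJ mol⁻¹)
    Rea + Sub.Rea → Imd (k = 0.290 L mol⁻¹ h⁻¹, Ea = 62.0 kJ mol⁻¹)
    Rea + Imd → Rea.Imd (k = 0.350 L mol⁻¹ h⁻¹, Ea = 67.0 kJ mol⁻¹)
    Imd ⇌ Sid (K = 0.450, k = 0.110 h⁻¹, Ea = 104 kJ mol⁻¹, ΔH = −44.0 kJ mol⁻¹)
    (constants at 40 °C)

In the midnight flask at 8.00 d, Rea stands at 0.11% of its charge and Sub.Rea at 49.9% of the Sub charged. The half-life of Sub.Rea by its step to Imd is then 840 d, far longer than the 4.0 d of waiting. Green's gain, divided by the 0.550 equivalents added, comes to 14.7% of the Sub charged per equivalent, beside the 15.2% reckoned. Carried from the midnight plateau to a neighbour flask charged like it but with 0.19 M of Rea, the reckoned return gives 25.7%, and that neighbour holds 24.5% of Imd at 8.0 d.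

(The runs were generated by integration with made-up constants.)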